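**Retrosynthetic overview**
1. Target 12 ⇐ triol 11 (primary-selective acetylation) ⇐ 14,15-acetonide 10.
2. Key disconnection C12–C13: light-driven samarium Barbier union of homodrimenyl iodide 5 with methyl ketone 8. C13 is set by chelation to the C14 centre already present in 8.
3. 5 ⇐ (−)-sclareol glycol 1 (exo-selective dehydration of the 8-OH, then OH → I); 1 supplies C5, C9 and C10.
4. 8 ⇐ methyl (S)-glycerate acetonide 6 (L-serine-derived); 6 supplies C14.
5. Ring order: rings A and B (the trans-decalin) are bought intact and no carbocycle is built; the dioxolane is only a temporary ring.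

Assumption: (−)-sclareol glycol (ambradiol, the industrial Ambrox precursor) and methyl (S)-2,2-dimethyl-1,3-dioxolane-4-carboxylate are taken as commercial; atom labels C1–C20 follow labdane numbering.

**Step 1**
Reactants: 1 (−)-sclareol glycol, (1R,2R,4aS,8aS)-1-(2-hydroxyethyl)-2,5,5,8a-tetramethyldecahydronaphthalen-2-ol
Product: 4 2-[(1S,4aS,8aS)-5,5,8a-trimethyl-2-methylidenedecahydronaphthalen-1-yl]ethan-1-ol, via TMS ether 2 (not isolated), via alkene TMS ether 3 (not isolated)
Conditions: TMSCl (1.05 equiv), pyridine (6 equiv), CH2Cl2, −20 °C; SOCl2 (1.5 equiv), −78 °C, 1 h; MeOH, −78 → 0 °C; chromatography on AgNO3-impregnated silica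
Reagents that add atoms: none
Why: Transient primary-selective silylation leaves only the tertiary 8-OH to form a chlorosulfite, whose pyridine-mediated anti E2 elimination from the equatorial C8–O bond can only use a C17 hydrogen, so the exocyclic alkene should dominate (I expect about 4:1 or better, endo isomers removed on AgNO3–silica), and the buffered methanol quench cleaves the silyl ether; no stereocentre is touched.

**Step 2**
Reactants: 4 2-[(1S,4aS,8aS)-5,5,8a-trimethyl-2-methylidenedecahydronaphthalen-1-yl]ethan-1-ol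
Product: 5 (1S,4aS,8aS)-1-(2-iodoethyl)-5,5,8a-trimethyl-2-methylidenedecahydronaphthalene
Conditions: I2 (1.2 equiv), PPh3 (1.2 equiv), imidazole (1.5 equiv), CH2Cl2, 0 °C → rt, dark
Reagents that add atoms: iodine, II
Why: Appel iodination, in which iodide displaces the primary alkoxyphosphonium by SN2 without touching a stereocentre or the exocyclic alkene.

**Step 3**
Reactants: 6 methyl (4S)-2,2-dimethyl-1,3-dioxolane-4-carboxylate
Product: 8 1-[(4S)-2,2-dimethyl-1,3-dioxolan-4-yl]ethan-1-one, via Weinreb amide 7 (not isolated)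
Conditions: MeNH(OMe)·HCl (1.5 equiv), iPrMgCl (3.0 equiv), THF, −20 °C; MeMgBr (1.5 equiv), −20 → 0 °C; aq. NH4Cl; careful distillation
Reagents that add atoms: methylmagnesium bromide, C[Mg]Br
Why: Weinreb ketone synthesis run in one flask: the chloromagnesium amide converts the ester into the Weinreb amide, whose stable magnesium chelate stops MeMgBr addition at the ketone stage, and the C14 centre is not deprotonated at −20 °C.

**Step 4**
Reactants: 5 (1S,4aS,8aS)-1-(2-iodoethyl)-5,5,8a-trimethyl-2-methylidenedecahydronaphthalene; 8 1-[(4S)-2,2-dimethyl-1,3-dioxolan-4-yl]ethan-1-one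
Product: 10 (2S)-2-[(4S)-2,2-dimethyl-1,3-dioxolan-4-yl]-4-[(1S,4aS,8aS)-5,5,8a-trimethyl-2-methylidenedecahydronaphthalen-1-yl]butan-2-ol, via alkylsamarium diiodide 9 (not isolated)
Conditions: 5 and 8 (1.5 equiv) added to SmI2 (2.5 equiv, 0.1 M in THF, no HMPA), hν (560–620 nm LEDs), −20 °C, Ar; aq. NH4Cl
Reagents that add atoms: none
Why: Proposed new method: a light-driven, HMPA-free samarium Barbier alkylation under chelation control — visible-light excitation of SmI2 makes divalent samarium reducing enough to cleave the unactivated C–I bond of 5 irreversibly at −20 °C, a second divalent samarium captures the primary radical as alkylsamarium 9, and because no HMPA blocks the metal the trivalent samarium chelates the carbonyl oxygen and the adjacent dioxolane oxygen of 8 so that C12 adds to the face anti to the ring CH2 (Cram chelate model, 1,2-induction from the bought C14 centre) and sets 13S; the closest known reactions are photo-accelerated SmI2 Barbier reactions of alkyl halides and thermal chelation-controlled SmI2 Barbier and Grignard additions to α-alkoxy ketones, which have not been combined on an α,β-dialkoxy ketone with an unactivated iodide.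

**Step 5**
Reactants: 10 (2S)-2-[(4S)-2,2-dimethyl-1,3-dioxolan-4-yl]-4-[(1S,4aS,8aS)-5,5,8a-trimethyl-2-methylidenedecahydronaphthalen-1-yl]butan-2-ol
Product: 11 (2S,3S)-3-methyl-5-[(1S,4aS,8aS)-5,5,8a-trimethyl-2-methylidenedecahydronaphthalen-1-yl]pentane-1,2,3-triol
Conditions: AcOH/H2O (4:1), 35 °C
Reagents that add atoms: none
Why: Acid-catalysed acetal hydrolysis of the terminal isopropylidene group under conditions too mild to isomerise the exocyclic alkene or ionise the tertiary alcohol; no stereocentre is involved.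

**Step 6**
Reactants: 11 (2S,3S)-3-methyl-5-[(1S,4aS,8aS)-5,5,8a-trimethyl-2-methylidenedecahydronaphthalen-1-yl]pentane-1,2,3-triol
Product: 12 (2S,3S)-2,3-dihydroxy-3-methyl-5-[(1S,4aS,8aS)-5,5,8a-trimethyl-2-methylidenedecahydronaphthalen-1-yl]pentyl acetate, i.e. (13S,14S)-15-acetoxylabd-8(17)-ene-13,14-diol (target)
Conditions: AcCl (1.05 equiv), 2,4,6-collidine (2 equiv), CH2Cl2, −78 °C
Reagents that add atoms: acetyl chloride, CC(=O)Cl
Why: Kinetically controlled acylation: with the hindered base at −78 °C the primary hydroxyl reacts far faster than the secondary one next to a quaternary carbon or the tertiary one, so only O15 is acetylated.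

**Compound list**
1 | (−)-sclareol glycol, (1R,2R,4aS,8aS)-1-(2-hydroxyethyl)-2,5,5,8a-tetramethyldecahydronaphthalen-2-ol | C[C@@]1(O)CC[C@H]2C(C)(C)CCC[C@]2(C)[C@H]1CCO | starting material
2 | (1R,2R,4aS,8aS)-2,5,5,8a-tetramethyl-1-[2-(trimethylsilyloxy)ethyl]decahydronaphthalen-2-ol | C[C@@]1(O)CC[C@H]2C(C)(C)CCC[C@]2(C)[C@H]1CCO[Si](C)(C)C | intermediate (not isolated)
3 | trimethyl{2-[(1S,4aS,8aS)-5,5,8a-trimethyl-2-methylidenedecahydronaphthalen-1-yl]ethoxy}silane | C=C1CC[C@H]2C(C)(C)CCC[C@]2(C)[C@H]1CCO[Si](C)(C)C | intermediate (not isolated)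
4 | 2-[(1S,4aS,8aS)-5,5,8a-trimethyl-2-methylidenedecahydronaphthalen-1-yl]ethan-1-ol | C=C1CC[C@H]2C(C)(C)CCC[C@]2(C)[C@H]1CCO | intermediate
5 | (1S,4aS,8aS)-1-(2-iodoethyl)-5,5,8a-trimethyl-2-methylidenedecahydronaphthalene | C=C1CC[C@H]2C(C)(C)CCC[C@]2(C)[C@H]1CCI | intermediate
6 | methyl (4S)-2,2-dimethyl-1,3-dioxolane-4-carboxylate | COC(=O)[C@@H]1COC(C)(C)O1 | starting material
7 | (4S)-N-methoxy-N,2,2-trimethyl-1,3-dioxolane-4-carboxamide | CON(C)C(=O)[C@@H]1COC(C)(C)O1 | intermediate (not isolated)
8 | 1-[(4S)-2,2-dimethyl-1,3-dioxolan-4-yl]ethan-1-one | CC(=O)[C@@H]1COC(C)(C)O1 | intermediate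
9 | diiodo{2-[(1S,4aS,8aS)-5,5,8a-trimethyl-2-methylidenedecahydronaphthalen-1-yl]ethyl}samarium (trivalent samarium) | C=C1CC[C@H]2C(C)(C)CCC[C@]2(C)[C@H]1CC[Sm](I)I | intermediate (not isolated)
10 | (2S)-2-[(4S)-2,2-dimethyl-1,3-dioxolan-4-yl]-4-[(1S,4aS,8aS)-5,5,8a-trimethyl-2-methylidenedecahydronaphthalen-1-yl]butan-2-ol | C=C1CC[C@H]2C(C)(C)CCC[C@]2(C)[C@H]1CC[C@](C)(O)[C@@H]3COC(C)(C)O3 | intermediate
11 | (2S,3S)-3-methyl-5-[(1S,4aS,8aS)-5,5,8a-trimethyl-2-methylidenedecahydronaphthalen-1-yl]pentane-1,2,3-triol | C=C1CC[C@H]2C(C)(C)CCC[C@]2(C)[C@H]1CC[C@](C)(O)[C@@H](O)CO | intermediate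
12 | (13S,14S)-15-acetoxylabd-8(17)-ene-13,14-diol | C=C1CC[C@H]2C(C)(C)CCC[C@]2(C)[C@H]1CC[C@](C)(O)[C@@H](O)COC(C)=O | target

**Step count and risks**
Total steps: 6. Longest linear sequence: 5 (steps 1, 2, 4, 5, 6); step 3 is the one-step side branch.

Most likely to fail:

1. Step 4 (the proposed new step). Risks are photoreduction of the chelated ketone (pinacol coupling or C14–O cleavage), reduction of the radical to the alkane, and a diastereomer ratio lower than hoped (the 13-epimer would be removed by chromatography of 10). The fallback sets out from 5 and comes back at 10. Iodide 5 is converted with Mg turnings (THF, 0 °C → rt) into the Grignard reagent {2-[(1S,4aS,8aS)-5,5,8a-trimethyl-2-methylidenedecahydronaphthalen-1-yl]ethyl}magnesium iodide F1, which is added to ketone 8 in THF at −78 °C and quenched with aq. NH4Cl. I expect Grignard additions to 4-acyl-2,2-dimethyl-1,3-dioxolanes to give the chelate-type diastereomer, so 10 would form with the same 13S configuration by known polar chemistry; this sense of induction should be confirmed on 10.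

2. Step 1. Risks are the exo/endo alkene ratio and ring closure to Ambrox if the silyl group is lost early. The fallback sets out from 1 and comes back at 4, and replaces the E2 dehydration by an ester pyrolysis. Diol 1 is fully acetylated (Ac2O, DMAP, Et3N, 50 °C) to the diacetate (1R,2R,4aS,8aS)-1-(2-acetoxyethyl)-2,5,5,8a-tetramethyldecahydronaphthalen-2-yl acetate F2. Heating F2 in DMSO with NaHCO3 at 150 °C (or in refluxing 2,4,6-collidine) effects thermal syn-elimination of the tertiary acetate through a cyclic transition state that reaches the freely rotating C17 hydrogens, giving 2-[(1S,4aS,8aS)-5,5,8a-trimethyl-2-methylidenedecahydronaphthalen-1-yl]ethyl acetate F3. Methanolysis (K2CO3 cat., MeOH, rt) then gives 4.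

3. Step 3. Risks are over-addition, partial epimerisation at C14 and loss of the volatile, water-soluble ketone. The fallback sets out from 6 and comes back at 8. Ester 6 is saponified (LiOH, 1.0 equiv, THF/H2O, 0 °C) and dried to lithium (4S)-2,2-dimethyl-1,3-dioxolane-4-carboxylate F4. F4 is treated with MeLi (1.1 equiv, Et2O, −78 → 0 °C) to give the dilithium gem-diolate, and inverse quench into cold aq. NH4Cl releases 8 (classical ketone synthesis from a lithium carboxylate and an organolithium).

**Further compounds**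
F1 | step 4 | {2-[(1S,4aS,8aS)-5,5,8a-trimethyl-2-methylidenedecahydronaphthalen-1-yl]ethyl}magnesium iodide | C=C1CC[C@H]2C(C)(C)CCC[C@]2(C)[C@H]1CC[Mg]I
F2 | step 1 | (1R,2R,4aS,8aS)-1-(2-acetoxyethyl)-2,5,5,8a-tetramethyldecahydronaphthalen-2-yl acetate | C[C@@]1(OC(C)=O)CC[C@H]2C(C)(C)CCC[C@]2(C)[C@H]1CCOC(C)=O
F3 | step 1 | 2-[(1S,4aS,8aS)-5,5,8a-trimethyl-2-methylidenedecahydronaphthalen-1-yl]ethyl acetate | C=C1CC[C@H]2C(C)(C)CCC[C@]2(C)[C@H]1CCOC(C)=O
F4 | step 3 | lithium (4S)-2,2-dimethyl-1,3-dioxolane-4-carboxylate | [Li+].[O-]C(=O)[C@@H]1COC(C)(C)O1
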